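Compound numbers 1–28 are fixed by the steps below and used in every section. Positions follow eremophilane numbering: ring A is C1–C5 plus C10, ring B is C5–C10, C14 is the methyl on C5, C15 the methyl on C4, and C11–C13 the isopropenyl group on C7. β denotes the face of the decalin that carries the C5 methyl group. "11,12,13-Trinoreremophilane" means the same 4,5-dimethyldecalin without the C7 side chain.

## The problem

1. The target is an eremophilane: rings A and B form a trans-fused decalin with an angular methyl group on C5, a methyl group on C4, an angelate on C3, an isopropenyl group on C7, a ketone at C8 and an (E)-3-methylpent-2-enoate on C9.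
2. Of the six stereocentres (C3, C4, C5, C7, C9, C10) only the quaternary C5 cannot be adjusted once made. The substituents on C3, C4, C7 and C9 are equatorial and the fusion is trans, so C5 must be set absolutely and must then steer the others.
3. The axial C5 methyl group is syn-axial to the β faces of C3, C7 and C9 and sends external reagents to the α face. That is right for carbon at C7 but wrong for hydride at C3 and C9, where the oxygen atoms, not the hydrogens, must be α.
4. The C8 ketone sits between an isopropenyl-bearing carbon and an acyloxy-bearing carbon. With acid or base the β,γ-unsaturated ketone epimerises at C7 or slips into conjugation (isopropylidene), and the α-acyloxy ketone can epimerise, eliminate or transfer its acyl group.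
5. The angelate isomerises to the tiglate when the acid is activated as an acyl donor or meets nucleophilic bases. Both esters are therefore best made with the acids as nucleophiles, and the C8 carbonyl should appear late under near-neutral conditions.
6. The feature that opens a short route is ring A together with C9. With the C3 oxygen written as a silyl enol ether across C3–C4 and C9 as a ketone, the bonds C1–C2 and C5–C10 are the two new bonds of a Diels–Alder reaction between a 2-silyloxydiene (C2 to C5) and a vinyl ketone (C1, C10, C9).
7. Because C6–C7–C8 ties C5 to C9, this cycloaddition is intramolecular. It closes both rings, creates the quaternary centre, and leaves the two carbonyl groups differentiated (C3 masked, C9 free).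

## Retrosynthesis

**28 to 26 and 27.** The alkyl C9–O bond of the pentenoate is cut, not the acyl C–O bond. An acylation would need the 9α-alcohol, which hydride cannot deliver because the C5 methyl group directs it to the α face, and it would expose the finished ketone to acyl-transfer bases. The forward reaction is a Mitsunobu inversion of the axial 9β-ketol 26 by acid 27: a substitution at a carbon next to a carbonyl group, under near-neutral conditions. The precursor lacks one ester and has the easily made C9 configuration.

**26 back to 22.** Three redox steps move the carbonyl from C9 to C8 while C9 keeps its oxygen. Ketol 26 comes from diol 25 by oxidation of the less hindered C8 carbinol, 25 from hydroxy ketone 24 by α-face hydride delivery, and 24 from silyl enol ether 22 by epoxidation. A direct base-mediated ketol isomerisation of 24 would be shorter, but it runs through an enediol under conditions that also move the isopropenyl double bond into conjugation. The forward steps must distinguish an enol ether from two other olefins and one of two secondary hydroxyl groups from the other.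

**22 to 20 and 21.** The C7–C11 bond is cut. Conjugate addition of isopropenylmagnesium bromide 21 to enone 20 is preferred to any alkylation next to a C8 ketone, for which no good isopropenyl electrophile exists and which would place the group beside a ketone under basic conditions. The reaction must attack C7 from the α face, which the axial C5 methyl group should enforce, and must store the enolate as its silyl ether.

**20 to 18 and 19, and 18 to 17.** The alkyl C3–O bond is cut in the same way as at C9: angelic acid 19 displaces the activated axial 3β-hydroxyl of 18 with inversion. Alcohol 18 comes from ene-dione 17 by reduction of the saturated C3 ketone only. In a saturated 3,9-dione the two carbonyl groups would be nearly equivalent, both β to the quaternary carbon. With C9 as an enone they differ enough for a borohydride to tell them apart.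

**17 to 15 to 13.** Ene-dione 17 comes from dienone 15 by epimerisation at C10 and unveiling of the C3 ketone with protonation at C4. Dienone 15 comes from adduct 13 by dehydrogenation across C7–C8. Dehydrogenating while C3 is still a silyl enol ether removes any question of which ketone is enolised.

**13 to 12.** The key cut opens C5–C10 and C1–C2 and unfolds both rings to the achiral trienone 12. No other single disconnection removes two rings, the quaternary centre and the C10 centre at once. The forward reaction must fix the absolute configuration at C5, and the rest is corrected or derived later.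

**12 to 11, then to 9 and 10, and 9 to 8.** The vinyl ketone comes from oxidation of allylic alcohol 11, made from aldehyde 9 and vinylmagnesium bromide 10. Aldehyde 9 comes from nitrile 8 by partial reduction. The enone must be created last, because it cannot coexist with the base needed to make the silyloxydiene. A nitrile is the one chain end that survives every earlier step and is still reducible in the presence of the diene.

**8 to 6 to 5 to 4.** The silyloxydiene comes from methyl ketone 6 by kinetic enolisation and O-silylation. Ketone 6 comes from ester 4 through amide 5. This order keeps the head group an unreactive, non-enolisable ester during the coupling.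

**4 to 2 and 3, and 2 to 1.** The C5–C6 bond (vinyl to alkyl) is cut. Cross-coupling of the stereodefined enol tosylate 2 with (3-cyanopropyl)zinc bromide 3 fixes the geometry of the tetrasubstituted olefin, which decides whether the tether can reach in the key step. A conjugate addition to an ynone with enolate methylation would pass through an allenolate and would not hold that geometry. The zinc reagent brings C6–C9, the four tether carbons. Tosylate 2 comes from β-keto ester 1.

## Roads not taken

**Alternative 1:** The cut is C7–C8. In the forward sense an aluminium Lewis acid would promote an intramolecular carbonyl-ene reaction in which an aldehyde carbon (C8) bonds to the inner carbon of a prenyl olefin (C7) and a methyl hydrogen passes to oxygen. Ring B closes and the isopropenyl group is created in the same event, giving the 8-ol A1.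

- Merits: the isopropenyl group is born out of conjugation at the alcohol oxidation level, C7 and C8 come out trans through a chair-like transition state, the C9 oxygen can be in place beforehand, and C8 is oxidised at the very end under neutral conditions.
- Weak points: the substrate is a fully substituted cyclohexane. Four ring A centres plus C9 must be built without the help of ring B. The α-alkoxy aldehyde is epimerisable, and aluminium chelation between the aldehyde and the C9 ether could change the facial course.
- Comparison: in the ring B endgame this road is better than the chosen one, which spends five steps and its main risks there. The chosen plan sets against it a one-step catalytic assembly of both rings and C5 from an achiral chain, and a much shorter route to the decalin.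

**Alternative 2:** The cuts are C4–C15 and C5–C6. A methylcuprate would add to C4 of an enantiopure cyclohexenone that already bears the C3 silyloxy group, anti to that group. The enolate would then be allylated at C5, giving ketone A2 with the C3, C4, C5 triad in one flask.

- Merits: three contiguous centres including the quaternary one are set at once, the absolute configuration comes from an existing stereocentre, and the C3 oxygen is correct from the start, so no inversion at C3 is needed.
- Weak points: no ring is formed. Ring B with C7, C8, C9 and the C10 centre must still be annulated in several C–C bond-forming steps, and alkylation of a cuprate-derived enolate next to a new stereocentre is sluggish.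
- Comparison: for the ring A triad, and for C3 in particular, this road is as good or better. The chosen plan sets against it the closure of both rings in one step and a C9 carbonyl already placed for the ring B work.

**Alternative 3:** The cut is C4–C5, read as a ring contraction of ring A to a cyclopentanone. In the forward sense a one-carbon unit carrying the C15 methyl and a selenium group is added to that carbonyl. A thiophilic silver salt then triggers a semipinacol shift in which C5 migrates from C3 to C4, giving enedione A3.

- Merits: the quaternary centre and its absolute configuration come from a bicyclic building block available by amine-catalysed aldol cyclisation, the more substituted carbon migrates, and the ring B carbonyl already sits at C8, so no carbonyl transposition is needed.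
- Weak points: the isopropenyl group would have to be introduced next to the C8 ketone with no conjugate-addition handle. The C9 oxygen and the trans fusion would have to be made from the C9–C10 enone olefin. The C3 and C8 carbonyls again need differentiation, and selenium and silver are used stoichiometrically.
- Comparison: this road is better on absolute stereocontrol and on the position of the ring B carbonyl. The chosen plan sets against it a C9 carbonyl that allows α-face conjugate addition at C7 and a ring fusion that is corrected by simple epimerisation.

Key step: step 9

Remarks on the chemistry: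

- The sense of induction in step 9 is set by the catalyst enantiomer. Either one can be made from the corresponding α,α-diphenylprolinol, and the configuration of the adduct from one calibration run settles the choice.
- Compounds 3, 10, 19, 21 and 27 are taken as purchasable, 19 and 27 as single olefin isomers.

## Steps

Step 1
Reactants: 1 methyl 2-methyl-3-oxobutanoate
Product: 2 methyl (E)-2-methyl-3-(4-methylbenzenesulfonyloxy)but-2-enoate
Conditions: TsCl, TMEDA, MeCN, 0 °C, no lithium salt
Reagents that add atoms: 4-methylbenzenesulfonyl chloride, Cc1ccc(cc1)S(=O)(=O)Cl
Why: Stereoselective enol tosylation of a β-keto ester; without a chelating cation the enolate oxygen turns away from the ester carbonyl, so the sulfonyloxy group should end trans to CO2Me (E), which fixes the later diene geometry.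

Step 2
Reactants: 2 methyl (E)-2-methyl-3-(4-methylbenzenesulfonyloxy)but-2-enoate; 3 (3-cyanopropyl)zinc bromide
Product: 4 methyl (E)-6-cyano-2,3-dimethylhex-2-enoate
Conditions: PdCl2(dppf) (5 mol %), THF, 50 °C
Reagents that add atoms: none
Why: Negishi cross-coupling; oxidative addition of zerovalent palladium into the ester-activated vinyl C–O bond and reductive elimination both go with retention, so the chain should replace the tosylate trans to the ester, and the nitrile is inert to the organozinc.

Step 3
Reactants: 4 methyl (E)-6-cyano-2,3-dimethylhex-2-enoate
Product: 5 (E)-6-cyano-N-methoxy-N,2,3-trimethylhex-2-enamide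
Conditions: MeNH(OMe)·HCl, AlMe3, CH2Cl2, 0 → 40 °C
Reagents that add atoms: N,O-dimethylhydroxylamine hydrochloride, CNOC.Cl
Why: Weinreb amide formation by aminolysis with the aluminium amide made in the flask; the strong reagent is chosen because the tetrasubstituted conjugated ester is hindered, and the nitrile is not attacked at this temperature.

Step 4
Reactants: 5 (E)-6-cyano-N-methoxy-N,2,3-trimethylhex-2-enamide
Product: 6 (E)-5,6-dimethyl-7-oxooct-5-enenitrile
Conditions: MeMgBr, THF, −20 → 0 °C; aq NH4Cl
Reagents that add atoms: methylmagnesium bromide, C[Mg]Br
Why: Weinreb ketone synthesis; the chelated adduct stops at the ketone stage, and in THF at 0 °C a Grignard reagent adds to the amide much faster than to an aliphatic nitrile.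

Step 5
Reactants: 6 (E)-5,6-dimethyl-7-oxooct-5-enenitrile
Product: 8 (E)-5,6-dimethyl-7-(triisopropylsilyloxy)octa-5,7-dienenitrile, via lithium dienolate 7 (not isolated)
Conditions: LiN(iPr)2, THF, −78 °C; then iPr3SiOSO2CF3, −78 → 0 °C
Reagents that add atoms: triisopropylsilyl trifluoromethanesulfonate, CC(C)[Si](OS(=O)(=O)C(F)(F)F)(C(C)C)C(C)C
Why: Kinetic enolate formation and O-silylation; the amide base takes a proton from the acetyl methyl group and not from the γ positions, giving the cross-conjugated 2-silyloxydiene and leaving the E tetrasubstituted olefin untouched.

Step 6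
Reactants: 8 (E)-5,6-dimethyl-7-(triisopropylsilyloxy)octa-5,7-dienenitrile
Product: 9 (E)-5,6-dimethyl-7-(triisopropylsilyloxy)octa-5,7-dienal
Conditions: iBu2AlH, toluene, −78 °C; aq potassium sodium tartrate, 0 °C
Reagents that add atoms: water, O
Why: Partial reduction of the nitrile to the aluminated aldimine and hydrolysis in a near-neutral work-up; the hindered silyl dienol ether tolerates hydride and a pH 7 work-up.

Step 7
Reactants: 9 (E)-5,6-dimethyl-7-(triisopropylsilyloxy)octa-5,7-dienal; 10 vinylmagnesium bromide
Product: 11 (E)-7,8-dimethyl-9-(triisopropylsilyloxy)deca-1,7,9-trien-3-ol (racemic)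
Conditions: THF, −78 °C; aq NH4Cl
Reagents that add atoms: none
Why: Grignard 1,2-addition to the aldehyde; the new carbinol centre forms as a racemate, which does not matter because it is oxidised in the next step.

Step 8
Reactants: 11 (E)-7,8-dimethyl-9-(triisopropylsilyloxy)deca-1,7,9-trien-3-ol
Product: 12 (E)-7,8-dimethyl-9-(triisopropylsilyloxy)deca-1,7,9-trien-3-one
Conditions: Dess–Martin periodinane, pyridine, CH2Cl2, 0 °C; used at once
Reagents that add atoms: none
Why: Dess–Martin oxidation of the allylic alcohol under buffered conditions that spare the silyl dienol ether; the vinyl ketone is kept cold and used directly to limit uncatalysed cycloaddition and polymerisation.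

Step 9
Reactants: 12 (E)-7,8-dimethyl-9-(triisopropylsilyloxy)deca-1,7,9-trien-3-one
Product: 13 (5S,10S)-3-(triisopropylsilyloxy)-11,12,13-trinoreremophil-3-en-9-one (5β-methyl; 10β-H; cis-fused)
Conditions: 1-(2-methylphenyl)-3,3-diphenyltetrahydro-1H,3H-pyrrolo[1,2-c][1,3,2]oxazaborole (20 mol %, enantiomer giving the (5S,10S) adduct), HN(SO2CF3)2 (16 mol %), CH2Cl2, −78 → −40 °C
Reagents that add atoms: none
Why: The cationic oxazaborolidinium binds the C9 carbonyl and the electron-rich 2-silyloxydiene adds in a concerted, asynchronous [4+2] cycloaddition in which the C1–C2 bond (enone β-carbon to enol ether terminus) runs ahead of the C5–C10 bond. The closest known reactions are the Lewis-acid-catalysed intramolecular Diels–Alder reaction of 1,7,9-decatrien-3-ones and the oxazaborolidinium-catalysed enantioselective Diels–Alder reaction of 2-silyloxydienes with enones. Ring A closes as the new cyclohexene of the cycloaddition; ring B closes through the C5–C10 bond as a six-membered ring holding the three-carbon tether and the carbonyl carbon (type 1 intramolecular mode). C10 is set by the enone face that the catalyst leaves open, and C5 is set relative to C10 by the endo transition state with the tether carbonyl under the diene, which gives the cis fusion and is favoured by the carbonyl-in-tether geometry and by Lewis acid activation. Since C10 is epimerised later, the step must deliver only the absolute configuration at C5, and this needs both high facial selectivity at the enone and high endo selectivity, because an exo adduct of the same enone face would carry the opposite C5. The E geometry fixed in steps 1 and 2 puts the tether outside and the methyl group inside the diene, the only arrangement in which the tether can reach, and regiochemistry is fixed by the tether and reinforced by the polarity of the silyloxydiene.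

Step 10
Reactants: 13 (5S,10S)-3-(triisopropylsilyloxy)-11,12,13-trinoreremophil-3-en-9-one
Product: 15 3-(triisopropylsilyloxy)-11,12,13-trinoreremophila-3,7-dien-9-one (5β-methyl; 10β-H; cis-fused), via lithium enolate 14 (not isolated)
Conditions: LiN(iPr)2, THF, −78 °C; then PhS(Cl)=NtBu, −78 °C
Reagents that add atoms: none
Why: Kinetic deprotonation at the C8 methylene (not the C10 methine) and dehydrogenation of the lithium enolate by the sulfinimidoyl chloride through sulfur transfer and syn-elimination, a one-pot counterpart of the Saegusa–Ito oxidation; the tetrasubstituted triisopropylsilyl enol ether in ring A is inert, so C3 and C9 stay differentiated.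

Step 11
Reactants: 15 3-(triisopropylsilyloxy)-11,12,13-trinoreremophila-3,7-dien-9-one (cis-fused)
Product: 17 11,12,13-trinoreremophil-7-ene-3,9-dione (4β,5β-dimethyl; 10α-H; trans-fused), via trans-fused silyl enol ether 16 (not isolated)
Conditions: DBU (0.3 equiv), toluene, 40 °C; then Bu4NF, AcOH, THF, −20 °C
Reagents that add atoms: none
Why: Base epimerisation at C10 should give the trans fusion, in which the axial C5 methyl group keeps a single syn-axial hydrogen; fluoride desilylation then releases the C3 enolate, which is protonated at C4 axially from the α face, anti to the C5 methyl group, to give the equatorial 4β-methyl group, also the expected thermodynamic epimer.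

Step 12
Reactants: 17 11,12,13-trinoreremophil-7-ene-3,9-dione (4β,5β-dimethyl; 10α-H)
Product: 18 3β-hydroxy-11,12,13-trinoreremophil-7-en-9-one (4β,5β-dimethyl; 10α-H)
Conditions: NaBH4, MeOH/CH2Cl2 (1:1), −78 °C
Reagents that add atoms: none
Why: Chemoselective borohydride reduction of a saturated ketone beside a conjugated enone, as in the Wieland–Miescher ketone series; the axial C5 methyl group blocks the β face of C3, so hydride enters from the α face and should give the axial 3β-alcohol, the sense known for 3-ketones of the friedelin type.

Step 13
Reactants: 18 3β-hydroxy-11,12,13-trinoreremophil-7-en-9-one; 19 angelic acid, (Z)-2-methylbut-2-enoic acid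
Product: 20 3α-angeloyloxy-11,12,13-trinoreremophil-7-en-9-one (4β,5β-dimethyl; 10α-H)
Conditions: PPh3, iPrO2CN=NCO2iPr, toluene, 0 → 23 °C
Reagents that add atoms: none
Why: Mitsunobu esterification with inversion; the strained axial oxygen is turned into a phosphonium leaving group and displaced from the open α face by angelate, giving the equatorial 3α-ester, and because the acid acts as the nucleophile and is never an acyl donor the Z olefin should stay intact.

Step 14
Reactants: 20 3α-angeloyloxy-11,12,13-trinoreremophil-7-en-9-one; 21 isopropenylmagnesium bromide
Product: 22 3α-angeloyloxy-9-(trimethylsilyloxy)eremophila-8,11-diene (4β,5β-dimethyl; 7β-H; 10α-H)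
Conditions: CuBr·SMe2 (20 mol %), Me3SiCl, THF, −78 °C; Et3N, cold aq NaHCO3
Reagents that add atoms: chlorotrimethylsilane, C[Si](C)(C)Cl
Why: Conjugate addition catalysed by monovalent copper and accelerated by the silyl chloride; the axial C5 methyl group is 1,3-syn-axial to the β face of C7, so the organocopper should add from the α face to give the equatorial 7α-isopropenyl group, and the enolate is stored as the C8–C9 silyl enol ether. The hindered trisubstituted angelate is a far poorer acceptor than the unsubstituted enone terminus.

Step 15
Reactants: 22 3α-angeloyloxy-9-(trimethylsilyloxy)eremophila-8,11-diene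
Product: 24 3α-angeloyloxy-8α-hydroxyeremophil-11-en-9-one, via silyloxy epoxide 23 (not isolated)
Conditions: dimethyldioxirane, acetone/CH2Cl2, −78 → −40 °C; then AcOH, H2O, THF, 0 °C
Reagents that add atoms: dimethyldioxirane, CC1(C)OO1
Why: Rubottom oxidation; the dioxirane epoxidises the electron-rich silyl enol ether much faster than the isopropenyl group or the electron-poor angelate, from the α face anti to the C5 methyl group, and mild acid opens the epoxide to the α-hydroxy ketone. The C8 configuration is of no lasting consequence because C8 becomes a ketone.

Step 16
Reactants: 24 3α-angeloyloxy-8α-hydroxyeremophil-11-en-9-one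
Product: 25 3α-angeloyloxyeremophil-11-ene-8α,9β-diol
Conditions: NaBH4, MeOH, −40 °C
Reagents that add atoms: none
Why: Borohydride reduction of the α-hydroxy ketone; as at C3, the β face of C9 is shielded by the syn-axial C5 methyl group, so hydride (free or delivered from the 8α-alkoxyborohydride) should enter from the α face and give the axial 9β-alcohol, as hydroxy ketones beside an angular methyl group usually do.

Step 17
Reactants: 25 3α-angeloyloxyeremophil-11-ene-8α,9β-diol
Product: 26 3α-angeloyloxy-9β-hydroxyeremophil-11-en-8-one
Conditions: TEMPO (10 mol %), PhI(OAc)2, CH2Cl2/pH 7 phosphate buffer, 0 → 23 °C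
Reagents that add atoms: none
Why: Oxoammonium oxidation, which is sensitive to steric hindrance; the 9β-hydroxyl is next to the ring fusion and syn-axial to the C5 methyl group, whereas the 8α-hydroxyl has only syn-axial hydrogens, so C8 should be oxidised first. The trans-diaxial diol cannot form the cyclic iodine ester needed for glycol cleavage, and the buffer protects the new β,γ-unsaturated ketone.

Step 18
Reactants: 26 3α-angeloyloxy-9β-hydroxyeremophil-11-en-8-one; 27 (E)-3-methylpent-2-enoic acid
Product: 28 3α-angeloyloxy-9α-[(E)-3-methylpent-2-enoyloxy]eremophil-11-en-8-one (target)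
Conditions: PPh3, iPrO2CN=NCO2iPr, THF, 0 → 23 °C
Reagents that add atoms: none
Why: Mitsunobu inversion at an α-ketol carbon; the axial 9β-oxyphosphonium group is displaced from the α face by the carboxylate in an SN2 reaction accelerated by the adjacent carbonyl, giving the equatorial 9α-ester. The near-neutral conditions should spare the β,γ-unsaturated ketone, the C7 centre and both enoates.

## Compound list

1 | methyl 2-methyl-3-oxobutanoate | COC(=O)C(C)C(C)=O | starting material
2 | methyl (E)-2-methyl-3-(4-methylbenzenesulfonyloxy)but-2-enoate | COC(=O)/C(C)=C(\C)OS(=O)(=O)c1ccc(C)cc1 | intermediate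
3 | (3-cyanopropyl)zinc bromide | N#CCCC[Zn]Br | starting material
4 | methyl (E)-6-cyano-2,3-dimethylhex-2-enoate | COC(=O)/C(C)=C(\C)CCCC#N | intermediate
5 | (E)-6-cyano-N-methoxy-N,2,3-trimethylhex-2-enamide | CON(C)C(=O)/C(C)=C(\C)CCCC#N | intermediate
6 | (E)-5,6-dimethyl-7-oxooct-5-enenitrile | CC(=O)/C(C)=C(\C)CCCC#N | intermediate
7 | lithium (E)-7-cyano-3,4-dimethylhepta-1,3-dien-2-olate (formed in the flask) | [Li]OC(=C)/C(C)=C(\C)CCCC#N | intermediate
8 | (E)-5,6-dimethyl-7-(triisopropylsilyloxy)octa-5,7-dienenitrile | C=C(O[Si](C(C)C)(C(C)C)C(C)C)/C(C)=C(\C)CCCC#N | intermediate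
9 | (E)-5,6-dimethyl-7-(triisopropylsilyloxy)octa-5,7-dienal | C=C(O[Si](C(C)C)(C(C)C)C(C)C)/C(C)=C(\C)CCCC=O | intermediate
10 | vinylmagnesium bromide | C=C[Mg]Br | starting material
11 | (E)-7,8-dimethyl-9-(triisopropylsilyloxy)deca-1,7,9-trien-3-ol (racemic) | C=C(O[Si](C(C)C)(C(C)C)C(C)C)/C(C)=C(\C)CCCC(O)C=C | intermediate
12 | (E)-7,8-dimethyl-9-(triisopropylsilyloxy)deca-1,7,9-trien-3-one | C=C(O[Si](C(C)C)(C(C)C)C(C)C)/C(C)=C(\C)CCCC(=O)C=C | intermediate
13 | (5S,10S)-3-(triisopropylsilyloxy)-11,12,13-trinoreremophil-3-en-9-one (5β-methyl; 10β-H; cis-fused) | O=C1CCC[C@]2(C)C(C)=C(O[Si](C(C)C)(C(C)C)C(C)C)CC[C@H]12 | intermediate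
14 | lithium 3-(triisopropylsilyloxy)-11,12,13-trinoreremophila-3,8-dien-9-olate (cis-fused; formed in the flask) | [Li]OC1=CCC[C@]2(C)C(C)=C(O[Si](C(C)C)(C(C)C)C(C)C)CC[C@H]12 | intermediate
15 | 3-(triisopropylsilyloxy)-11,12,13-trinoreremophila-3,7-dien-9-one (5β-methyl; 10β-H; cis-fused) | O=C1C=CC[C@]2(C)C(C)=C(O[Si](C(C)C)(C(C)C)C(C)C)CC[C@H]12 | intermediate
16 | 3-(triisopropylsilyloxy)-11,12,13-trinoreremophila-3,7-dien-9-one (5β-methyl; 10α-H; trans-fused; formed in the flask) | O=C1C=CC[C@]2(C)C(C)=C(O[Si](C(C)C)(C(C)C)C(C)C)CC[C@@H]12 | intermediate
17 | 11,12,13-trinoreremophil-7-ene-3,9-dione (4β,5β-dimethyl; 10α-H; trans-fused) | O=C1C=CC[C@]2(C)[C@@H](C)C(=O)CC[C@@H]12 | intermediate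
18 | 3β-hydroxy-11,12,13-trinoreremophil-7-en-9-one (4β,5β-dimethyl; 10α-H) | O=C1C=CC[C@]2(C)[C@@H](C)[C@@H](O)CC[C@@H]12 | intermediate
19 | angelic acid, (Z)-2-methylbut-2-enoic acid | C/C=C(/C)C(=O)O | starting material
20 | 3α-angeloyloxy-11,12,13-trinoreremophil-7-en-9-one (4β,5β-dimethyl; 10α-H) | O=C1C=CC[C@]2(C)[C@@H](C)[C@H](OC(=O)/C(C)=C\C)CC[C@@H]12 | intermediate
21 | isopropenylmagnesium bromide (prop-1-en-2-ylmagnesium bromide) | CC(=C)[Mg]Br | starting material
22 | 3α-angeloyloxy-9-(trimethylsilyloxy)eremophila-8,11-diene (4β,5β-dimethyl; 7β-H; 10α-H) | C=C(C)[C@@H]1C[C@]2(C)[C@@H](C)[C@H](OC(=O)/C(C)=C\C)CC[C@H]2C(O[Si](C)(C)C)=C1 | intermediate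
23 | 3α-angeloyloxy-8α,9α-epoxy-9β-(trimethylsilyloxy)eremophil-11-ene (formed in the flask) | C=C(C)[C@@H]1C[C@]2(C)[C@@H](C)[C@H](OC(=O)/C(C)=C\C)CC[C@H]2[C@]3(O[Si](C)(C)C)O[C@H]13 | intermediate
24 | 3α-angeloyloxy-8α-hydroxyeremophil-11-en-9-one | C=C(C)[C@@H]1C[C@]2(C)[C@@H](C)[C@H](OC(=O)/C(C)=C\C)CC[C@H]2C(=O)[C@@H]1O | intermediate
25 | 3α-angeloyloxyeremophil-11-ene-8α,9β-diol | C=C(C)[C@@H]1C[C@]2(C)[C@@H](C)[C@H](OC(=O)/C(C)=C\C)CC[C@H]2[C@@H](O)[C@@H]1O | intermediate
26 | 3α-angeloyloxy-9β-hydroxyeremophil-11-en-8-one | C=C(C)[C@@H]1C[C@]2(C)[C@@H](C)[C@H](OC(=O)/C(C)=C\C)CC[C@H]2[C@@H](O)C1=O | intermediate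
27 | (E)-3-methylpent-2-enoic acid | CC/C(C)=C/C(=O)O | starting material
28 | 3α-angeloyloxy-9α-[(E)-3-methylpent-2-enoyloxy]eremophil-11-en-8-one (4β,5β-dimethyl; 7β-H; 10α-H; 3R,4R,5R,7S,9S,10R) | C=C(C)[C@@H]1C[C@]2(C)[C@@H](C)[C@H](OC(=O)/C(C)=C\C)CC[C@H]2[C@H](OC(=O)/C=C(\C)CC)C1=O | target

## Step count and least certain steps

Total: 18 steps. Longest linear sequence: 18 steps (1 to 28); compounds 3, 10, 19, 21 and 27 enter as purchased reagents.

**Step 9 (key step).**
- What may go wrong: slow cycloaddition, because the methyl group on the diene terminus must sit inside the s-cis diene. Then stepwise conjugate addition of the enol ether without ring closure, or protodesilylation of the diene by the acidic catalyst, can take over. Incomplete facial or endo selectivity would lower the enantiomeric purity at C5, and uncatalysed background cyclisation would do the same.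
- Fallback: trienone 12 is cyclised with an achiral Lewis acid (Me2AlCl, CH2Cl2, −78 °C) or by gentle heating to the racemic cis-fused adduct F1. Its enantiomers are separated by preparative chromatography on a chiral stationary phase, and the (5S,10S) enantiomer re-enters the route as 13.

**Step 13.**
- What may go wrong: elimination from the activated axial alcohol toward C2 or C4 (antiperiplanar axial hydrogens), or acyl transfer with retention if the hindered hydroxyl fails to attack phosphorus.
- Fallback: this sets out from 17 and replaces inversion by thermodynamic reduction. Li in NH3/THF with t-BuOH at −78 °C should reduce the C3 ketone to the equatorial 3α-alkoxide and the enone to its C8–C9 lithium enolate. After removal of ammonia, Me3SiCl/Et3N gives the bis-silyl compound 3α,9-bis(trimethylsilyloxy)-11,12,13-trinoreremophil-8-ene F2. Pd(OAc)2 in MeCN (Saegusa–Ito oxidation) restores the enone as the 3α-trimethylsilyl ether F3, and dilute acid frees the 3α-hydroxy enone F4. Esterification of F4 with 19 through the 2,4,6-trichlorobenzoyl mixed anhydride (Yamaguchi conditions, at or below room temperature to limit isomerisation to the tiglate) returns to the route at 20.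

**Step 17.**
- What may go wrong: oxidation at C9 instead of C8 or at both carbinols (poor site selectivity), and conjugation of the new β,γ-unsaturated ketone.
- Fallback: this sets out from 20 and separates the two hydroxyls by protection instead of by rate. The conjugate addition of 21 is run with Et3SiCl to give the triethylsilyl enol ether F5. Dimethyldioxirane followed by warming gives, by silyl migration, the 8α-triethylsilyloxy 9-ketone F6. NaBH4 gives the 9β-alcohol F7, and MeSO2Cl/Et3N gives the 9β-mesylate F8. HF·pyridine frees the C8 hydroxyl to give the hydroxy mesylate F9, and Dess–Martin periodinane gives the 8-keto 9β-mesylate F10. Displacement with the caesium salt of 27 in DMF (SN2 with inversion next to the carbonyl) gives 28 directly, so step 18 is bypassed as well.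

**Step 18.**
- What may go wrong: esterification with retention through an acyloxyphosphonium pathway, because the 9β-hydroxyl is hindered; elimination toward C10 to the conjugated 9-en-8-one; tautomerisation of the ketol.
- Fallback: this sets out from 26 and brings the C9 oxygen in from the α face instead of inverting it. SmI2 in THF/MeOH at −78 °C removes the C9 hydroxyl to give the 8-ketone F11. LiN(SiMe3)2 with Me3SiCl at −78 °C gives the less substituted C8–C9 silyl enol ether F12. Dimethyldioxirane and then mild acid give the 9α-hydroxy 8-ketone F13, the oxygen entering anti to the C5 methyl group. Carbodiimide esterification with 27 (dicyclohexylcarbodiimide, catalytic 4-dimethylaminopyridine, 0 °C) returns to the route at 28.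

## Further compounds

F1 | step 9 | racemic cis-fused adduct (1:1 mixture of 13 and its mirror image) | O=C1CCC[C@]2(C)C(C)=C(O[Si](C(C)C)(C(C)C)C(C)C)CC[C@H]12.O=C1CCC[C@@]2(C)C(C)=C(O[Si](C(C)C)(C(C)C)C(C)C)CC[C@@H]12
F2 | step 13 | 3α,9-bis(trimethylsilyloxy)-11,12,13-trinoreremophil-8-ene (4β,5β-dimethyl; 10α-H) | C[Si](C)(C)OC1=CCC[C@]2(C)[C@@H](C)[C@H](O[Si](C)(C)C)CC[C@@H]12
F3 | step 13 | 3α-(trimethylsilyloxy)-11,12,13-trinoreremophil-7-en-9-one (4β,5β-dimethyl; 10α-H) | O=C1C=CC[C@]2(C)[C@@H](C)[C@H](O[Si](C)(C)C)CC[C@@H]12
F4 | step 13 | 3α-hydroxy-11,12,13-trinoreremophil-7-en-9-one (4β,5β-dimethyl; 10α-H) | O=C1C=CC[C@]2(C)[C@@H](C)[C@H](O)CC[C@@H]12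
F5 | step 17 | 3α-angeloyloxy-9-(triethylsilyloxy)eremophila-8,11-diene | C=C(C)[C@@H]1C[C@]2(C)[C@@H](C)[C@H](OC(=O)/C(C)=C\C)CC[C@H]2C(O[Si](CC)(CC)CC)=C1
F6 | step 17 | 3α-angeloyloxy-8α-(triethylsilyloxy)eremophil-11-en-9-one | C=C(C)[C@@H]1C[C@]2(C)[C@@H](C)[C@H](OC(=O)/C(C)=C\C)CC[C@H]2C(=O)[C@@H]1O[Si](CC)(CC)CC
F7 | step 17 | 3α-angeloyloxy-8α-(triethylsilyloxy)eremophil-11-en-9β-ol | C=C(C)[C@@H]1C[C@]2(C)[C@@H](C)[C@H](OC(=O)/C(C)=C\C)CC[C@H]2[C@@H](O)[C@@H]1O[Si](CC)(CC)CC
F8 | step 17 | 3α-angeloyloxy-9β-(methanesulfonyloxy)-8α-(triethylsilyloxy)eremophil-11-ene | C=C(C)[C@@H]1C[C@]2(C)[C@@H](C)[C@H](OC(=O)/C(C)=C\C)CC[C@H]2[C@@H](OS(C)(=O)=O)[C@@H]1O[Si](CC)(CC)CC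
F9 | step 17 | 3α-angeloyloxy-9β-(methanesulfonyloxy)eremophil-11-en-8α-ol | C=C(C)[C@@H]1C[C@]2(C)[C@@H](C)[C@H](OC(=O)/C(C)=C\C)CC[C@H]2[C@@H](OS(C)(=O)=O)[C@@H]1O
F10 | step 17 | 3α-angeloyloxy-9β-(methanesulfonyloxy)eremophil-11-en-8-one | C=C(C)[C@@H]1C[C@]2(C)[C@@H](C)[C@H](OC(=O)/C(C)=C\C)CC[C@H]2[C@@H](OS(C)(=O)=O)C1=O
F11 | step 18 | 3α-angeloyloxyeremophil-11-en-8-one | C=C(C)[C@@H]1C[C@]2(C)[C@@H](C)[C@H](OC(=O)/C(C)=C\C)CC[C@H]2CC1=O
F12 | step 18 | 3α-angeloyloxy-8-(trimethylsilyloxy)eremophila-8,11-diene | C=C(C)[C@@H]1C[C@]2(C)[C@@H](C)[C@H](OC(=O)/C(C)=C\C)CC[C@H]2C=C1O[Si](C)(C)C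
F13 | step 18 | 3α-angeloyloxy-9α-hydroxyeremophil-11-en-8-one | C=C(C)[C@@H]1C[C@]2(C)[C@@H](C)[C@H](OC(=O)/C(C)=C\C)CC[C@H]2[C@H](O)C1=O
A1 | alternative 1 | 3α-(tert-butyldimethylsilyloxy)-9α-(4-methoxybenzyloxy)eremophil-11-en-8β-ol (4β,5β-dimethyl; 7β-H; 10α-H) | C=C(C)[C@@H]1C[C@]2(C)[C@@H](C)[C@H](O[Si](C)(C)C(C)(C)C)CC[C@H]2[C@H](OCc3ccc(OC)cc3)[C@H]1O
A2 | alternative 2 | 2-allyl-2,3-dimethyl-4-(tert-butyldimethylsilyloxy)cyclohexan-1-one with the C3, C4 and C5 configuration of the target | C=CC[C@]1(C)[C@@H](C)[C@H](O[Si](C)(C)C(C)(C)C)CCC1=O
A3 | alternative 3 | 4β,5β-dimethyl-11,12,13-trinoreremophil-9-ene-3,8-dione | O=C1CC[C@]2(C)[C@@H](C)C(=O)CCC2=C1
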